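The runs are calculated on assumed constants.

Choose the set-up by the partner level it holds while product forms, not by its time.

| flask | substrate | coupling partner | remark | time |
|---|---|---|---|---|
| Wednesday's | 0.25 M | 0.375 M | run made earlier |  |
| Monday's | 0.25 M | 0.19 M | run made earlier |  |
| Thursday's | 0.25 M | 0.75 M | run made earlier |  |
| Tuesday's | 0.12 M | 0.375 M | run made earlier |  |
| noon | 0.25 M | 0.375 M (fed, over 3.20 min) | a stirred flask in which coupling partner is dosed at a steady rate over 3.20 min without added volume, worked up at 4.0 min | 4.0 min |
| spring | 0.25 M | 0.375 M | one stirred flow tank at steady state, fed with the mixture as stated, mean residence time 40.0 min |  |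
| summer | 0.25 M | 0.375 M | a single well-mixed tank run continuously and read at steady state, 4.0 min in it on average |  |
| winter | 0.25 M | 0.375 M | a closed flask charged with all of it at once and left for 4.0 min | 4.0 min |

| run | time / min | target / % | side product / % |
|---|---|---|---|
| Wednesday's | 0.333 | 1.5 | 0 |
| Wednesday's | 0.667 | 3.2 | 2.6 |
| Wednesday's | 1.00 | 6.8 | 8.7 |
| Wednesday's | 1.33 | 9.4 | 13.1 |
| Wednesday's | 1.50 | 11.4 | 15.5 |
| Wednesday's | 2.00 | 15.7 | 23.3 |
| Wednesday's | 2.50 | 19.2 | 32.5 |
| Monday's | 0.333 | 0.4 | 0 |
| Monday's | 0.667 | 0.7 | 2.0 |
| Monday's | 1.00 | 1.1 | 4.9 |
| Monday's | 1.33 | 3.1 | 8.3 |
| Monday's | 1.50 | 3.4 | 11.6 |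
| Monday's | 2.00 | 3.7 | 16.7 |
| Monday's | 2.50 | 5.3 | 24.5 |
| Thursday's | 0.167 | 1.0 | 0.9 |
| Thursday's | 0.333 | 2.6 | 1.3 |
| Thursday's | 0.667 | 10.6 | 4.6 |
| Thursday's | 1.00 | 19.6 | 9.6 |
| Thursday's | 1.33 | 29.7 | 12.9 |
| Thursday's | 2.00 | 44.4 | 23.1 |
| Thursday's | 2.50 | 51.3 | 27.0 |
| Tuesday's | 0.200 | 0.2 | 0.5 |
| Tuesday's | 0.333 | 1.1 | 0.2 |
| Tuesday's | 0.667 | 3.8 | 2.6 |
| Tuesday's | 1.33 | 14.6 | 13.1 |
| Tuesday's | 2.50 | 33.4 | 31.2 |

(each reading ± 0.5 percentage points)

- the stated concentrations are those of everything mixed, before any reaction; amounts are the same in each set-up
- the feed brings no volume worth counting
- the earlier runs were made in a closed, stirred flask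

* the set-up with the highest share of target in all that became target or side product, at the outlet or at the end ("none" if the first two lie within 2 percentage points) (noon / spring / summer / winter / none)
* share of target in all that became target or side product, at the outlet or at the end, noon
* share of target in all that became target or side product, at the outlet or at the end, spring
* share of target in all that became target or side product, at the outlet or at the end, summer
* share of target in all that became target or side product, at the outlet or at the end, winter

Start with the main step alone: substrate and coupling partner give target, and the share is 100%. Now add the side route. From Monday to Thursday the partner charge rises 3.95-fold. Target at 2.50 min rises ten times, but side product goes from 24.5 % to 27.0 %. Wednesday's side product at that time, 32.5 %, stands above Monday's, so side product does respond to partner. I read partner as taken twice on the way to target: once before a branch point, in a step side product shares, and once after it, in a step side product doesn't take.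

Past the branch, target grows with partner level and side product doesn't. The share formed at any moment is then partner level divided by partner level plus a constant. Thursday's run reads that constant. Between 1.33 min and 2.50 min, target gains 22 percentage points and side product 14 points, a ratio of 1.53. If the substrate has taken its first partner by then, the partner level averages 0.399 M. That gives 0.260 M, the break-even partner level, at which both routes run equally fast. Partner level over this constant is the selectivity factor of the branch.

Third, let partner be spent: one per substrate, one more per target. A tank's contents sit at outlet level, so the share follows directly from that level. Spring's 40.0 min is 16.0 times Wednesday's run, so I assume full conversion there. The balance then gives 0.0713 M of partner and a share of 21.5 %.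

Winter has Wednesday's charge. That run's share at 2.50 min is 37.1 %, and partner near 0.0770 M makes new product 22.8 % target. So I put winter between those two, with spring lower. I carry no partner level for noon or summer, so I name no winner.

The forecast named spring, with 23 % for noon, 53 % for spring, 40 % for summer and 39 % for winter, on the ground that “Selectivity therefore favours high partner and low substrate”, and its spring differs from mine.

The flask gives summer as best at 37.0 %, then winter at 34.1 %, noon at 33.0 % and spring at 25.4 %.

    intermediate A → intermediate B (k = 0.0220 s⁻¹)
    coupling partner + intermediate B → target (k = 0.0360 M⁻¹ s⁻¹)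
    substrate + coupling partner → intermediate A (k = 0.0970 M⁻¹ s⁻¹)
    intermediate B → side product (k = 0.00850 s⁻¹)

Spring's outlet carries 67.0 % side product, in percent of the substrate charged. Through the break-even level as I read it, with its scatter, spring's share gives an estimate of 0.0885 M of partner at the outlet, and summer's share an estimate of 0.153 M.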